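Take the east run, the flask asked about and followed so far, and divide the target it made by the time and by the catalyst it holds.

common to all: starting material 0.20 M; free catalyst 0.22 mM

| run | second substrate | protic impurity | remark |
|---|---|---|---|
| east | 0.20 M | 0.040 M | the very flask that is asked about, followed so far |
| north-west | 0.20 M | 0.060 M | run made earlier |
| flask | 0.200 M | 0.0400 M |  |

| run | time / s | target / % | starting material / % |
|---|---|---|---|
| east | 12.0 | 10.3 | 77.3 |
| east | 25.0 | 20.0 | 64.5 |
| east | 40.0 | 31.6 | 50.4 |
| east | 50.0 | 38.1 | 41.6 |
| north-west | 10.0 | 8.0 | 75.5 |
| north-west | 20.0 | 15.7 | 61.7 |
| north-west | 50.0 | 38.6 | 33.1 |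

(standard deviation of a reading: 0.5 percentage points)

* factor on the rate of making target when 20 % of the starting material are converted if free catalyst is charged twice over
* factor on the rate when 20 % of the starting material are converted if free catalyst is charged at 0.040 mM instead

- the earlier runs were read with a standard deviation of 0.5 percentage points
- no earlier run changes the charge of free catalyst; that part of a forecast is a guess

Start with the main step by itself. Catalyst is 0.110 % of the starting material charged, and east gave 38.1 % target in 50.0 s. That defines the turnover rate, target made per second per catalyst charged: 6.93 s⁻¹. In east, target came at 0.480 min⁻¹ of the charge over the first 25.0 s and 0.434 min⁻¹ over the next 25.0 s, while starting material fell to 41.6 %. We read these east figures as close to zero order in starting material, so we take the rate as the turnover rate times the catalyst, giving factors of 2 and 0.182.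

Now add the protic impurity. At the last readings 20 percentage points of the charge is missing in east against an impurity charge of 20.0 %, and 28 points in north-west against 30.0 %. We read this as the impurity taking starting material, yet at 50.0 s north-west shows 38.6 % target and east 38.1 %. Our factors stay.

The rest, second substrate, appears in no reading, so we correct nothing for it. The catalyst order itself remains a guess.

The forecast gives 1.95 (1.5 to 2.1) and 0.19 (0.15 to 0.4), on the ground that “the catalyst looks saturated and is not poisoned”. Its central values differ from our 2 and 0.182.

The simulation gives 2.00 and 0.182.

    starting material + free catalyst ⇌ catalyst intermediate A (K = 390 M⁻¹, k = 1600 M⁻¹ s⁻¹)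
    catalyst intermediate A → free catalyst + target (k = 7.50 s⁻¹)
    second substrate + free catalyst ⇌ catalyst intermediate B (K = 5.00 M⁻¹, k = 50.0 M⁻¹ s⁻¹)
    catalyst intermediate B → free catalyst + second product (k = 310 s⁻¹)
    starting material + protic impurity → quenched substrate (k = 0.440 M⁻¹ s⁻¹)

At 0.200 min the flask held 95.4 % of its catalyst as catalyst intermediate A, the resting state, beside 4.42 % free and 0.137 % as catalyst intermediate B. Our turnover rate, read from east, times the catalyst of this flask gives 0.457 min⁻¹ of the charge, and the rate at 20 % conversion stands at 0.473 min⁻¹. For the flask charged at 0.040 mM, the same turnover rate gives 0.0831 min⁻¹, where the rate at 20 % conversion stands at 0.0860 min⁻¹.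

All runs were computed from invented constants; noise was put on by code.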